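The ratio I want is target still to come over material still on its way to target, late in a run, and a plateau does not show it directly.

| setting | north-west | south | alder | larch | maple |
|---|---|---|---|---|---|
| starting material | 0.050 M | 0.10 M | 0.050 M | 0.050 M | 0.050 M (fed, over 3.20 d) |
| precatalyst | 0.5 mol% | 0.5 mol% | 0.5 mol% | 0.5 mol% | 0.5 mol% |
| remark | run made earlier | run made earlier | everything together in a closed stirred flask, run for 4.0 d | a single well-mixed tank run continuously and read at steady state, 4.0 d in it on average | a stirred flask in which starting material is dosed at a steady rate over 3.20 d without added volume, worked up at 4.0 d |
| time |  |  | 4.0 d |  | 4.0 d |

- north-west (time / d: target / %, starting material / %): 0.625: 15.1, 7.8; 1.25: 31.5, 1.2; 1.67: 36.2, 0; 2.50: 38.9, 0.3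
- south (time / h: target / %, starting material / %): 5.00: 3.6, 42.1; 10.0: 13.5, 16.6; 15.0: 24.8, 8.0; 20.0: 34.0, 2.6

(scatter of a reading: 0.5 percentage points)

- the stated concentrations are those of everything mixed, before any reaction; amounts are the same in each set-up
- the feed brings no volume worth counting
- the earlier runs were made in a closed, stirred flask

1. the set-up with the highest amount of target at the outlet or at the end, in percent of the starting material put in ("none" if the first two lie within 2 percentage points) (alder / larch / maple / none)
2. amount of target at the outlet or at the end, in percent of the starting material put in, alder
3. amount of target at the outlet or at the end, in percent of the starting material put in, larch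
4. amount of target at the outlet or at the end, in percent of the starting material put in, maple

Starting material falls at 0.170 /h in the north-west run and 0.173 /h in the south run, about the same. Target lags, so I put an unseen intermediate between them. In the north-west run, the slope of target falls from 0.112 /d to 0.0325 /d of the charge, so I read a pseudo-first-order clearing rate of 0.0824 /h for the intermediate. The two-step formula with these rates puts 41.2% of the charge in the intermediate at 0.625 d. So 48.5% is my late share, the target still to come divided by the material still on its way.

But is that share real, or does it come from a poor pool estimate? If the plateau's 38.9% held from the start, target at 0.625 d would be 19.8%, and the reading is 15.1%, far beyond the scatter. The early share is 29.6%, less than the late one, and these readings do not tell me what lowers it; I carry the late share as my estimate.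

Alder repeats the north-west recipe, so I stay near 38.9%. Two tank stages in series give larch 40.6%. Averaging the two-step tail over maple's feed gives a completion of 94.0%, hence 45.6%, more than larch. I choose maple.

The forecast differs: alder best, with 39.5%, 31.5% and 35.5%, on the words “I assume a fixed ceiling”.

The flask gives 39.4% for alder, 43.5% for larch and 49.8% for maple, so maple is best.

    starting material → intermediate (k = 0.150 /h)
    catalyst + intermediate → catalyst + target (k = 220 /M/h)
    intermediate → decomposed reagent (k = 0.0400 /h)
    precatalyst → catalyst (k = 0.0990 /h)
    starting material + intermediate → side product (k = 1.10 /M/h)

Side product, each unit holding two of the charge, ends at 7.62% in maple against 19.7% in alder. My late share times maple's completion stands 4.2 percentage points under the flask. The share itself, 48.5%, stands 4 points under maple left to 40.0 d, which reaches 52.5%.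

The numbers in the tables are calculated on assumed constants; scatter was added.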